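# Synthesis plan for (3S)-3,5-dihydroxy-3-[4-hydroxy-2-methoxy-3-(3-methylbut-2-en-1-yl)phenyl]-7-methoxy-2,3-dihydro-4H-chromen-4-one (26)

Atom labels follow the chroman-4-one: O1, C2, C3, C4, C4a, C5–C8, C8a for rings C and A, and C1'–C6' for ring B.

## The problem

The target is a 3-hydroxyisoflavanone. Ring A is fused to the pyranone ring C, and C3 carries both ring B and a tertiary hydroxyl. C3 is therefore a fully substituted carbinol between the C4 ketone, the C2 methylene and an ortho-methoxylated arene.

C3 is the only stereocentre (S). No second centre can relay to it, so a catalyst or reagent has to set it. It has no α-hydrogen, so it cannot be epimerised and cannot be corrected later.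

Two pairs of similar oxygens must be told apart. Ring A must end with 5-OH free and 7-OMe methylated. Ring B must end with 2'-OMe and 4'-OH, with the prenyl group wedged between them at C3'.

The fragile parts are:
- the prenyl group next to the 4'-phenol (acid closes it to a chroman, electrophiles attack the alkene);
- the tertiary benzylic α-hydroxy ketone (acid dehydrates it to the isoflavone; hot base invites retro-aldol loss of C2 while ring C is open);
- the electron-rich arenes.

The enabling feature is the 1,3,5-oxygen pattern of ring A around the acyl-bearing C4a. C5–C6–C7–C8, with one free and one methylated oxygen, is a 1,3-dimethoxy-1-silyloxybutadiene. C4a–C8a is the alkyne of an ynone, with bromine on C8a standing in for O1. Building ring A this way separates 5-OH from 7-OMe without any selective demethylation.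

## Retrosynthesis

**26 ⇐ 25.** Only the 4'-oxygen is still protected in the last intermediate 25. A MOM ether is kept there because it is the stronger of the two directing groups when the prenyl group is placed on ring B. It also survives the organolithium, rhodium, silver and copper steps. The forward step must cleave it without protic acid or heat.

**25 ⇐ 24.** Ring C is opened at O1–C8a. Cutting O1–C2 would need a phenol at C8a, and cutting C4–C4a would need ring A as a preformed reagent. Only the aryl C–O cut leaves ring A as a 2-bromoaryl ketone that a benzannulation can deliver. Diol 24 is open-chain. The forward reaction must etherify the primary hydroxyl in a six-membered closure and leave the tertiary one alone.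

**24 ⇐ 23.** Both hydroxyls of 24 have to be masked wherever an ynone is present, because they would add to it. One acetonide does this with a single group and a single weakly acidic removal.

**23 ⇐ 17 + 21.** Ring A is cut at C4a–C5 and C8–C8a. This turns a 1,2,3,5-tetrasubstituted arene into two open-chain partners. Diene 21 carries C5–C8 and both oxygens in their final state. Bromoynone 17 carries C4, C4a, C8a and the complete chiral core. Introducing a preformed ring A by aryl-metal acylation is the neighbouring option, but it would require a 2-bromo-6-oxy-4-methoxyphenyl nucleophile that has no regiochemically clean source. The forward reaction must be regioselective (diene CH2 to the bromine-bearing carbon) and must close the ring faster than bromide is lost.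

**21 ⇐ 19 ⇐ 18.** The diene is the silyl ketene acetal of the enol ether 19, which comes from methyl acetoacetate 18 in one step.

**17 ⇐ 16 ⇐ 13 + 14.** The ynone is cut at C4–C4a. Ester 13 acylates the acetylide of silyl alkyne 14 to give 16. Bromine is exchanged for silicon last, so the sensitive bromoalkyne exists for one step only.

**13 ⇐ 12 ⇐ 11 ⇐ 8 + 10.** The quaternary carbinol is cut at C3–C1'. Asymmetric dihydroxylation of a 1,1-disubstituted alkene would be the classical neighbour, but the prenyl alkene is more reactive than any such alkene and would have to be introduced afterwards on a crowded ring. Catalytic aryl transfer from boronic acid 8 to ketoester 10 tolerates the prenyl group. It sets C3 in the step that joins the two halves, giving 11. Methanolysis then gives diol 12 and ketalisation gives 13. The catalyst must deliver the aryl group to the Re face of the ketone.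

**10 ⇐ 9; 8 ⇐ 5 ⇐ 2 + 3; 2 ⇐ 1.** Ketoester 10 is methyl bromopyruvate 9 with bromide replaced by pivalate. Boronic acid 8 comes from bromide 5 by halogen–metal exchange. Bromide 5 comes from MOM ether 2 and prenyl bromide 3 by metalation at the one position flanked by both oxygens. Ether 2 comes from the commercial phenol 1.

## Roads not taken

**Alternative 1: ring B by Danheiser benzannulation.**
- Cut: ring B is the ring that is built, through C1'–C2', C3'–C4' and C4'–C5'.
- Forward step: irradiation of the diazo enone A1 would give a vinylketene by Wolff rearrangement. A1 already holds C2, the protected C3 carbinol, the ester that becomes C4 and the ring A aryl ether. A (2+2) addition of the prenyl-bearing methoxyalkyne A2, a four-electron opening and a six-electron closure would then give phenol A3.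
- Merits: the 2'-OMe/3'-prenyl/4'-OH pattern, the hardest substitution problem of the molecule, follows from the alkyne regiochemistry, with the 4'-hydroxyl free. Here it is better than the chosen plan, which needs a lithium amide metalation of a bromoarene to place the prenyl group.
- Weak points: the diazo carbon sits next to a fully substituted, oxygenated centre, so diazo transfer is slow and 1,2-shifts of the carbene compete. The photolysis is run on an aryl bromide. Ring C must still be closed by bromine–lithium exchange and attack on the ester. Ring A arrives as the 5,7-dimethyl ether, so the 5-methyl ether must be cleaved selectively by a Lewis acid beside the prenyl phenol and the C3 carbinol. The stereocentre must be made without an aryl nucleophile.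
- Comparison: the chosen plan is not shorter in its ring B chemistry. It avoids the late demethylation, because its benzannulation makes 5-OH and 7-OMe different from the start.

**Alternative 2: difluoro ring A and intramolecular substitution.**
- Cut: O1–C8a, as in the chosen plan, but ring A is bought as a 2,6-difluoro-4-methoxyphenyl group.
- Forward step: the primary alkoxide of hydroxy ketone A4 displaces one of two equivalent ortho fluorines to give chromanone A5.
- Merits: this is the most reliable ring closure of the four. It needs no metal and has no regiochemistry. The arene is lithiated cleanly between its fluorines, and the tertiary hydroxyl is masked while the ring closes. In this respect it is better than the chosen plan, whose benzannulation has no direct precedent and whose copper step runs with the tertiary hydroxyl free. Its chemistry is therefore kept as the fallback for step 12.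
- Weak points: A5 carries fluorine where the 5-hydroxyl belongs. The second substitution, by a hydroxide equivalent, takes place on a ring that has become more electron-rich and next to a base-sensitive α-alkoxy ketone. The tertiary hydroxyl needs its own protecting group, and ring A is carried, not built.
- Comparison: against the better precedent of A5, the chosen plan offers a ring A that emerges with 5-OH and 7-OMe in place. Its bromine is consumed in the ring closure itself, so no atom has to be exchanged afterwards.

**Alternative 3: aryne annulation.**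
- Cut: two bonds of ring C at once, O1–C8a and C4–C4a.
- Forward step: the primary alkoxide of dioxolanone A6 adds to the aryne A7 at the future C8a. The aryl anion formed at C4a attacks the lactone carbonyl, and collapse of the acetal frees the C3 hydroxyl, giving chromanone A8 in one operation.
- Merits: it is the most convergent of the plans, and in bonds formed per step it is better than the chosen plan. The inductive effect of the neighbouring methoxy group should steer the alkoxide to the correct aryne carbon.
- Weak points: the aryl anion can be protonated by the alcohol before it acylates, so plain aryl ether formation competes. The aryne precursor and the quaternary dioxolanone each need several steps, the latter by an alkylation that must set the same stereocentre. A8 again has both ring A oxygens methylated, so the 5-methyl ether must be cleaved selectively at the end, beside the 2'-methyl ether, the prenyl group and the MOM ether.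
- Comparison: the chosen plan accepts three steps after its key step in exchange for never having to demethylate.

Key step: step 12

## Route

Remark: in the step lines, Ar = 2-methoxy-4-(methoxymethoxy)-3-(3-methylbut-2-en-1-yl)phenyl.

Assumption: the sense of induction of the chiral diene in step 5 is assigned beforehand on a model ketoester, and the ligand enantiomer that sends the aryl group to the Re face of the ketone is used.

Remark: the silyl ketene acetal double bond of 21 is drawn E. Its geometry has no consequence, because that carbon becomes aromatic.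

Step 1
Reactants: 1 4-bromo-3-methoxyphenol
Product: 2 1-bromo-2-methoxy-4-(methoxymethoxy)benzene
Conditions: MOMCl, i-Pr2NEt, CH2Cl2, 0 °C → rt
Reagents that add atoms: chloromethyl methyl ether, COCCl
Why: Williamson-type O-alkylation of the phenol under amine base; the MOM ether is stable to all later basic and organometallic steps and will act as the stronger directing group in step 2.

Step 2
Reactants: 2 1-bromo-2-methoxy-4-(methoxymethoxy)benzene; 3 1-bromo-3-methylbut-2-ene (prenyl bromide)
Product: 5 1-bromo-2-methoxy-4-(methoxymethoxy)-3-(3-methylbut-2-en-1-yl)benzene, via aryllithium 4 (not isolated)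
Conditions: lithium 2,2,6,6-tetramethylpiperidide (from TMPH and n-BuLi), THF, −78 °C; CuBr·SMe2 (10 mol%), 3, −78 → 0 °C
Reagents that add atoms: none
Why: Directed ortho-metalation with a hindered lithium amide, which deprotonates without bromine–lithium exchange; the C–H flanked by OMe and OMOM is the most acidic and best-coordinated site, and copper-catalysed SN2 allylation of the aryllithium should give the linear prenyl arene.

Step 3
Reactants: 5 1-bromo-2-methoxy-4-(methoxymethoxy)-3-(3-methylbut-2-en-1-yl)benzene
Product: 8 [2-methoxy-4-(methoxymethoxy)-3-(3-methylbut-2-en-1-yl)phenyl]boronic acid, via aryllithium 6 (not isolated), via lithium aryltriisopropoxyborate 7 (not isolated)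
Conditions: n-BuLi, THF, −78 °C; B(Oi-Pr)3, −78 °C → rt; aq. NH4Cl
Reagents that add atoms: triisopropyl borate, CC(C)OB(OC(C)C)OC(C)C; water, O
Why: Bromine–lithium exchange at −78 °C outruns deprotonation of the benzylic–allylic CH2; borylation and hydrolysis at near-neutral pH should give the boronic acid with the MOM ether intact.

Step 4
Reactants: 9 methyl 3-bromo-2-oxopropanoate (methyl bromopyruvate)
Product: 10 methyl 3-[(2,2-dimethylpropanoyl)oxy]-2-oxopropanoate
Conditions: CsO2CCMe3, MeCN, 0 °C → rt
Reagents that add atoms: cesium 2,2-dimethylpropanoate, [Cs+].CC(C)(C)C([O-])=O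
Why: SN2 displacement of an α-bromo ketone by a carboxylate; the pivalate is chosen because it resists the aqueous base of the next step better than an acetate.

Step 5
Reactants: 8 arylboronic acid ArB(OH)2; 10 methyl 3-(pivaloyloxy)-2-oxopropanoate
Product: 11 methyl (2S)-3-[(2,2-dimethylpropanoyl)oxy]-2-hydroxy-2-[2-methoxy-4-(methoxymethoxy)-3-(3-methylbut-2-en-1-yl)phenyl]propanoate
Conditions: [RhCl(C2H4)2]2 (2.5 mol%), chiral 2,5-diphenylbicyclo[2.2.2]octa-2,5-diene (5.5 mol%, enantiomer for Re-face attack), KOH (aq., 0.2 equiv), dioxane, 30 °C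
Reagents that add atoms: none
Why: Rhodium-catalysed enantioselective 1,2-addition of an arylboronic acid to an α-ketoester: transmetalation gives an aryl complex of monovalent rhodium that inserts the activated ketone, and the chiral diene selects the Re face, which gives the S carbinol; this is the only stereocentre and it is set here.

Step 6
Reactants: 11 methyl (2S)-2-Ar-2-hydroxy-3-(pivaloyloxy)propanoate
Product: 12 methyl (2S)-2,3-dihydroxy-2-[2-methoxy-4-(methoxymethoxy)-3-(3-methylbut-2-en-1-yl)phenyl]propanoate
Conditions: NaOMe (0.3 equiv), MeOH, 0 °C → rt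
Reagents that add atoms: none
Why: Base-catalysed transesterification removes the primary pivalate, while exchange at the methyl ester is degenerate; the low temperature keeps the β-hydroxy ester from retro-aldol cleavage.

Step 7
Reactants: 12 methyl (2S)-2-Ar-2,3-dihydroxypropanoate
Product: 13 methyl (4S)-4-[2-methoxy-4-(methoxymethoxy)-3-(3-methylbut-2-en-1-yl)phenyl]-2,2-dimethyl-1,3-dioxolane-4-carboxylate
Conditions: Me2C(OMe)2, PPTS (cat.), acetone, rt
Reagents that add atoms: 2,2-dimethoxypropane, COC(C)(C)OC
Why: Acid-catalysed transketalisation to the five-membered acetonide masks both hydroxyls with one group; pyridinium tosylate at room temperature should not touch the aryl MOM ether.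

Step 8
Reactants: 13 methyl (4S)-4-Ar-2,2-dimethyl-1,3-dioxolane-4-carboxylate; 14 ethynyl(trimethyl)silane
Product: 16 1-{(4S)-4-[2-methoxy-4-(methoxymethoxy)-3-(3-methylbut-2-en-1-yl)phenyl]-2,2-dimethyl-1,3-dioxolan-4-yl}-3-(trimethylsilyl)prop-2-yn-1-one, via lithium (trimethylsilyl)acetylide 15 (not isolated)
Conditions: 14, n-BuLi, THF, −78 °C; then 13, −78 → −40 °C; AcOH, −78 °C
Reagents that add atoms: none
Why: Acylation of a lithium acetylide by an α-alkoxy ester; the chelated tetrahedral adduct should persist at low temperature and collapse only on the cold quench, and the quaternary α-carbon disfavours a second addition.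

Step 9
Reactants: 16 TMS-ynone
Product: 17 3-bromo-1-{(4S)-4-[2-methoxy-4-(methoxymethoxy)-3-(3-methylbut-2-en-1-yl)phenyl]-2,2-dimethyl-1,3-dioxolan-4-yl}prop-2-yn-1-one
Conditions: NBS (1.1 equiv), AgNO3 (10 mol%), acetone, rt, dark
Reagents that add atoms: N-bromosuccinimide, O=C1CCC(=O)N1Br
Why: Silver-catalysed desilylative bromination of a trimethylsilyl alkyne through a silver acetylide; in acetone this should be much faster than electrophilic bromination of ring B or the prenyl alkene.

Step 10
Reactants: 18 methyl 3-oxobutanoate (methyl acetoacetate)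
Product: 19 methyl (2E)-3-methoxybut-2-enoate
Conditions: HC(OMe)3, H2SO4 (cat.), MeOH, rt; distillation
Reagents that add atoms: trimethyl orthoformate, COC(OC)OC
Why: Acid-catalysed enol ether formation from a β-keto ester with an orthoformate; conjugation with the ester favours the E isomer.

Step 11
Reactants: 19 methyl (2E)-3-methoxybut-2-enoate
Product: 21 (1E)-1,3-dimethoxy-1-(trimethylsilyloxy)buta-1,3-diene, via lithium dienolate 20 (not isolated)
Conditions: LiN(i-Pr)2, THF, −78 °C; Me3SiCl, −78 → 0 °C
Reagents that add atoms: chlorotrimethylsilane, C[Si](C)(C)Cl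
Why: γ-Deprotonation of the vinylogous ester gives the extended dienolate, and O-silylation gives the silyl ketene acetal diene, which is used at once without chromatography.

Step 12
Reactants: 17 bromoalkynyl ketone; 21 (1E)-1,3-dimethoxy-1-(trimethylsilyloxy)buta-1,3-diene
Product: 23 (2-bromo-6-hydroxy-4-methoxyphenyl){(4S)-4-[2-methoxy-4-(methoxymethoxy)-3-(3-methylbut-2-en-1-yl)phenyl]-2,2-dimethyl-1,3-dioxolan-4-yl}methanone, via cyclohexa-1,4-diene cycloadduct 22 (not isolated)
Conditions: 21 (2.5 equiv), PhMe, 70 °C; then SiO2, EtOAc, rt
Reagents that add atoms: none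
Why: Proposed new method: diene 21 is a vinylogous ketene acetal with its largest HOMO coefficient on the terminal CH2, and ynone 17 has its largest LUMO coefficient on the bromine-bearing β-carbon, so an asynchronous thermal (4+2) cycloaddition should join CH2 to the β-carbon (C8–C8a) and the ketene-acetal carbon to the α-carbon (C4a–C5); the closest known reaction type is the cycloaddition–aromatisation of 1,1-dialkoxy-3-silyloxy- and 1,3-dialkoxy-1-silyloxybutadienes with acetylenic ketones and esters and with haloquinones, and 3-halopropiolates are known dienophiles, but a 1-bromoalkynyl ketone has not been paired with this diene class. Ring A is closed in an intermolecular cycloaddition mode, four carbons from the diene and two from the alkyne, giving cyclohexa-1,4-diene 22, which is already at the arene oxidation level. Loss of Me3SiOMe from the mixed ketal carbon and enolisation of the dienone on silica should then give the phenol, so the oxygen next to the acyl group (C5) emerges free and hydrogen-bonded to the ketone while the C7 oxygen stays methylated. The ketal carbon of 22 is a transient stereocentre that disappears on aromatisation, and the quaternary C3 centre is a spectator that cannot epimerise. The step needs regioselectivity, which the polarity match secures because the ketone and not the bromine governs the polarisation of the alkyne. It also needs ring closure to win over conjugate addition followed by loss of bromide, which is favoured by toluene without any Lewis acid, so that no free allenolate with a β-bromide has time to form. The quaternary carbon shields the ketone from 1,2-attack and the acetonide keeps both hydroxyls from adding to the ynone.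

Step 13
Reactants: 23 bromoaryl ketone acetonide
Product: 24 (2S)-1-(2-bromo-6-hydroxy-4-methoxyphenyl)-2,3-dihydroxy-2-[2-methoxy-4-(methoxymethoxy)-3-(3-methylbut-2-en-1-yl)phenyl]propan-1-one
Conditions: AcOH/H2O (4:1), 45 °C
Reagents that add atoms: none
Why: Acid-catalysed acetonide hydrolysis; aqueous acetic acid is weak enough to spare the aryl MOM ether and the prenyl group, and the adjacent ketone disfavours ionisation of the tertiary benzylic C–O bond.

Step 14
Reactants: 24 bromoaryl ketone diol
Product: 25 (3S)-3,5-dihydroxy-7-methoxy-3-[2-methoxy-4-(methoxymethoxy)-3-(3-methylbut-2-en-1-yl)phenyl]-2,3-dihydro-4H-chromen-4-one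
Conditions: CuI (10 mol%), 3,4,7,8-tetramethyl-1,10-phenanthroline (20 mol%), Cs2CO3, PhMe, 90 °C
Reagents that add atoms: none
Why: Ullmann-type intramolecular C–O coupling catalysed by monovalent copper closes ring C at O1–C8a in a six-membered mode; the aryl bromide is activated by the ortho ketone, primary alkoxides couple far faster than tertiary ones, and C3 has no α-hydrogen to lose.

Step 15
Reactants: 25 4'-O-MOM chromanone
Product: 26 (3S)-3,5-dihydroxy-3-[4-hydroxy-2-methoxy-3-(3-methylbut-2-en-1-yl)phenyl]-7-methoxy-2,3-dihydro-4H-chromen-4-one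
Conditions: ZnBr2, n-PrSH, CH2Cl2, 0 °C
Reagents that add atoms: none
Why: Lewis acid-assisted thiolysis of the MOM acetal: ZnBr2 activates the acetal and the thiol captures the methoxymethyl cation; the conditions are aprotic, cold and brief, so cyclisation of the prenyl group onto the new phenol and dehydration of the C3 carbinol should not compete.

## Compound list

1 | 4-bromo-3-methoxyphenol | COc1cc(O)ccc1Br | starting material
2 | 1-bromo-2-methoxy-4-(methoxymethoxy)benzene | COCOc1ccc(Br)c(OC)c1 | intermediate
3 | 1-bromo-3-methylbut-2-ene (prenyl bromide) | CC(C)=CCBr | starting material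
4 | [3-bromo-2-methoxy-6-(methoxymethoxy)phenyl]lithium | [Li]c1c(OC)c(Br)ccc1OCOC | intermediate (not isolated)
5 | 1-bromo-2-methoxy-4-(methoxymethoxy)-3-(3-methylbut-2-en-1-yl)benzene | COCOc1ccc(Br)c(OC)c1CC=C(C)C | intermediate
6 | [2-methoxy-4-(methoxymethoxy)-3-(3-methylbut-2-en-1-yl)phenyl]lithium | [Li]c1ccc(OCOC)c(CC=C(C)C)c1OC | intermediate (not isolated)
7 | lithium [2-methoxy-4-(methoxymethoxy)-3-(3-methylbut-2-en-1-yl)phenyl]tri(propan-2-yloxy)borate | [Li+].CC(C)O[B-](OC(C)C)(OC(C)C)c1ccc(OCOC)c(CC=C(C)C)c1OC | intermediate (not isolated)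
8 | [2-methoxy-4-(methoxymethoxy)-3-(3-methylbut-2-en-1-yl)phenyl]boronic acid | OB(O)c1ccc(OCOC)c(CC=C(C)C)c1OC | intermediate
9 | methyl 3-bromo-2-oxopropanoate | COC(=O)C(=O)CBr | starting material
10 | methyl 3-[(2,2-dimethylpropanoyl)oxy]-2-oxopropanoate | COC(=O)C(=O)COC(=O)C(C)(C)C | intermediate
11 | methyl (2S)-3-[(2,2-dimethylpropanoyl)oxy]-2-hydroxy-2-[2-methoxy-4-(methoxymethoxy)-3-(3-methylbut-2-en-1-yl)phenyl]propanoate | CC(C)(C)C(=O)OC[C@@](O)(c1ccc(OCOC)c(CC=C(C)C)c1OC)C(=O)OC | intermediate
12 | methyl (2S)-2,3-dihydroxy-2-[2-methoxy-4-(methoxymethoxy)-3-(3-methylbut-2-en-1-yl)phenyl]propanoate | OC[C@@](O)(c1ccc(OCOC)c(CC=C(C)C)c1OC)C(=O)OC | intermediate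
13 | methyl (4S)-4-[2-methoxy-4-(methoxymethoxy)-3-(3-methylbut-2-en-1-yl)phenyl]-2,2-dimethyl-1,3-dioxolane-4-carboxylate | COC(=O)[C@@]1(COC(C)(C)O1)c2ccc(OCOC)c(CC=C(C)C)c2OC | intermediate
14 | ethynyl(trimethyl)silane | C#C[Si](C)(C)C | starting material
15 | lithium (trimethylsilyl)acetylide | [Li]C#C[Si](C)(C)C | intermediate (not isolated)
16 | 1-{(4S)-4-[2-methoxy-4-(methoxymethoxy)-3-(3-methylbut-2-en-1-yl)phenyl]-2,2-dimethyl-1,3-dioxolan-4-yl}-3-(trimethylsilyl)prop-2-yn-1-one | C[Si](C)(C)C#CC(=O)[C@@]1(COC(C)(C)O1)c2ccc(OCOC)c(CC=C(C)C)c2OC | intermediate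
17 | 3-bromo-1-{(4S)-4-[2-methoxy-4-(methoxymethoxy)-3-(3-methylbut-2-en-1-yl)phenyl]-2,2-dimethyl-1,3-dioxolan-4-yl}prop-2-yn-1-one | BrC#CC(=O)[C@@]1(COC(C)(C)O1)c2ccc(OCOC)c(CC=C(C)C)c2OC | intermediate (precursor of the key step)
18 | methyl 3-oxobutanoate (methyl acetoacetate) | COC(=O)CC(C)=O | starting material
19 | methyl (2E)-3-methoxybut-2-enoate | CO/C(C)=C/C(=O)OC | intermediate
20 | lithium 1,3-dimethoxybuta-1,3-dien-1-olate | C=C(OC)C=C(O[Li])OC | intermediate (not isolated)
21 | (1E)-1,3-dimethoxy-1-(trimethylsilyloxy)buta-1,3-diene | C=C(OC)/C=C(/O[Si](C)(C)C)OC | intermediate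
22 | {2-bromo-4,6-dimethoxy-6-[(trimethylsilyl)oxy]cyclohexa-1,4-dien-1-yl}{(4S)-4-[2-methoxy-4-(methoxymethoxy)-3-(3-methylbut-2-en-1-yl)phenyl]-2,2-dimethyl-1,3-dioxolan-4-yl}methanone (mixture of epimers at the ketal carbon) | COC1=CC(OC)(O[Si](C)(C)C)C(C(=O)[C@@]2(COC(C)(C)O2)c3ccc(OCOC)c(CC=C(C)C)c3OC)=C(Br)C1 | intermediate (not isolated)
23 | (2-bromo-6-hydroxy-4-methoxyphenyl){(4S)-4-[2-methoxy-4-(methoxymethoxy)-3-(3-methylbut-2-en-1-yl)phenyl]-2,2-dimethyl-1,3-dioxolan-4-yl}methanone | COc1cc(O)c(c(Br)c1)C(=O)[C@@]2(COC(C)(C)O2)c3ccc(OCOC)c(CC=C(C)C)c3OC | intermediate (product of the key step)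
24 | (2S)-1-(2-bromo-6-hydroxy-4-methoxyphenyl)-2,3-dihydroxy-2-[2-methoxy-4-(methoxymethoxy)-3-(3-methylbut-2-en-1-yl)phenyl]propan-1-one | COc1cc(O)c(c(Br)c1)C(=O)[C@@](O)(CO)c2ccc(OCOC)c(CC=C(C)C)c2OC | intermediate
25 | (3S)-3,5-dihydroxy-7-methoxy-3-[2-methoxy-4-(methoxymethoxy)-3-(3-methylbut-2-en-1-yl)phenyl]-2,3-dihydro-4H-chromen-4-one | COc1cc(O)c2c(c1)OC[C@@](O)(c1ccc(OCOC)c(CC=C(C)C)c1OC)C2=O | intermediate
26 | (3S)-3,5-dihydroxy-3-[4-hydroxy-2-methoxy-3-(3-methylbut-2-en-1-yl)phenyl]-7-methoxy-2,3-dihydro-4H-chromen-4-one | COc1cc(O)c2c(c1)OC[C@@](O)(c1ccc(O)c(CC=C(C)C)c1OC)C2=O | target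

## Step count and risks

Total: 15 steps. Longest linear sequence: 12 steps, from 1 to 26 through steps 1, 2, 3, 5, 6, 7, 8, 9, 12, 13, 14 and 15. Step 4 and steps 10–11 are one-step and two-step side branches.

**Step 12 (key step, proposed new method).**
- What may go wrong: conjugate addition of the diene terminus to the bromine-bearing carbon followed by expulsion of bromide, so that the alkynyl group is transferred and no ring closes. Hydrolysis or thermal loss of the silyl ketene acetal before it reacts is the second risk.
- Fallback (known chemistry, from 13, rejoining at 25): ring A is carried in as a difluoroarene. 1,3-Difluoro-5-methoxybenzene F1 is lithiated between its fluorines (n-BuLi, THF, −78 °C) to (2,6-difluoro-4-methoxyphenyl)lithium F2. Ester 13 acylates F2 to give the difluoroaryl ketone F3. Aqueous acetic acid frees the diol F4. K2CO3 in DMF closes ring C by intramolecular nucleophilic aromatic substitution of one of the two equivalent ortho fluorines, giving the 5-fluorochromanone F5. KOH in DMSO–water then replaces the remaining fluorine, activated by the ortho carbonyl, with hydroxyl to give 25.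

**Step 2.**
- What may go wrong: incomplete metalation between the two oxygens, or metalation next to bromine followed by halogen migration, which would give mixtures of prenylated regioisomers.
- Fallback (from prenyl bromide 3, rejoining at 8): the halogen is changed to chlorine, which tolerates n-BuLi. Commercial 4-chloro-3-methoxyphenol F6 replaces 1 and is protected (MOMCl, i-Pr2NEt) as 1-chloro-2-methoxy-4-(methoxymethoxy)benzene F7. n-BuLi (THF, −20 °C) lithiates F7 between the oxygens to [3-chloro-2-methoxy-6-(methoxymethoxy)phenyl]lithium F8. CuBr·SMe2 and 3 give the prenylated chloride F9. Miyaura borylation (Pd2(dba)3, XPhos, B2pin2, KOAc, dioxane, 100 °C) gives the pinacol boronate F10. NaIO4 and NH4OAc in acetone–water cleave the pinacol ester to boronic acid 8.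

**Step 5.**
- What may go wrong: poor facial selectivity with an ortho-substituted, hindered boronic acid on an aliphatic ketoester, and protodeboronation competing with slow transmetalation.
- Fallback (from 8 and 10, rejoining at 12): catalyst control is replaced by classical resolution. Addition with [Rh(OH)(cod)]2 and no chiral ligand gives the racemic hydroxy ester F11. LiOH in THF–water removes both ester groups to give the racemic dihydroxy acid F12. Crystallisation with 1-phenylethanamine of the appropriate hand gives the salt F13 of the S acid; screening shows which enantiomer of the amine gives the less soluble salt with this acid. Dilute citric acid frees the (2S)-acid F14, and MeI with KHCO3 in DMF gives diol ester 12.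

**Step 14.**
- What may go wrong: closure through the tertiary alkoxide to a five-membered ring, and retro-aldol loss of C2 as formaldehyde under hot carbonate before the coupling occurs.
- Fallback (from 23, rejoining at 25): ring C is closed at O1–C2 instead. Hydroxylation of the aryl bromide (Pd2(dba)3, tBuXPhos, KOH, dioxane–water, 80 °C) gives the symmetrical 2,6-dihydroxyaryl ketone F15. Aqueous acetic acid gives the tetraol F16. A Mitsunobu reaction (PPh3, diisopropyl azodicarboxylate, THF, 0 °C) then closes the ring by attack of either of the two equivalent phenols on the activated primary carbon, which the tertiary hydroxyl cannot do at the arene, to give 25.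

Further compounds
F1 | step 12 | 1,3-difluoro-5-methoxybenzene | COc1cc(F)cc(F)c1
F2 | step 12 | (2,6-difluoro-4-methoxyphenyl)lithium | [Li]c1c(F)cc(OC)cc1F
F3 | step 12 | (2,6-difluoro-4-methoxyphenyl){(4S)-4-[2-methoxy-4-(methoxymethoxy)-3-(3-methylbut-2-en-1-yl)phenyl]-2,2-dimethyl-1,3-dioxolan-4-yl}methanone | COc1cc(F)c(c(F)c1)C(=O)[C@@]2(COC(C)(C)O2)c3ccc(OCOC)c(CC=C(C)C)c3OC
F4 | step 12 | (2S)-1-(2,6-difluoro-4-methoxyphenyl)-2,3-dihydroxy-2-[2-methoxy-4-(methoxymethoxy)-3-(3-methylbut-2-en-1-yl)phenyl]propan-1-one | COc1cc(F)c(c(F)c1)C(=O)[C@@](O)(CO)c2ccc(OCOC)c(CC=C(C)C)c2OC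
F5 | step 12 | (3S)-5-fluoro-3-hydroxy-7-methoxy-3-[2-methoxy-4-(methoxymethoxy)-3-(3-methylbut-2-en-1-yl)phenyl]-2,3-dihydro-4H-chromen-4-one | COc1cc(F)c2c(c1)OC[C@@](O)(c1ccc(OCOC)c(CC=C(C)C)c1OC)C2=O
F6 | step 2 | 4-chloro-3-methoxyphenol | COc1cc(O)ccc1Cl
F7 | step 2 | 1-chloro-2-methoxy-4-(methoxymethoxy)benzene | COCOc1ccc(Cl)c(OC)c1
F8 | step 2 | [3-chloro-2-methoxy-6-(methoxymethoxy)phenyl]lithium | [Li]c1c(OC)c(Cl)ccc1OCOC
F9 | step 2 | 1-chloro-2-methoxy-4-(methoxymethoxy)-3-(3-methylbut-2-en-1-yl)benzene | COCOc1ccc(Cl)c(OC)c1CC=C(C)C
F10 | step 2 | 2-[2-methoxy-4-(methoxymethoxy)-3-(3-methylbut-2-en-1-yl)phenyl]-4,4,5,5-tetramethyl-1,3,2-dioxaborolane | COCOc1ccc(B2OC(C)(C)C(C)(C)O2)c(OC)c1CC=C(C)C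
F11 | step 5 | racemic methyl 3-[(2,2-dimethylpropanoyl)oxy]-2-hydroxy-2-[2-methoxy-4-(methoxymethoxy)-3-(3-methylbut-2-en-1-yl)phenyl]propanoate | CC(C)(C)C(=O)OCC(O)(c1ccc(OCOC)c(CC=C(C)C)c1OC)C(=O)OC
F12 | step 5 | racemic 2,3-dihydroxy-2-[2-methoxy-4-(methoxymethoxy)-3-(3-methylbut-2-en-1-yl)phenyl]propanoic acid | OCC(O)(c1ccc(OCOC)c(CC=C(C)C)c1OC)C(=O)O
F13 | step 5 | 1-phenylethanaminium (2S)-2,3-dihydroxy-2-[2-methoxy-4-(methoxymethoxy)-3-(3-methylbut-2-en-1-yl)phenyl]propanoate (the amine, a single enantiomer, is drawn without its configuration) | OC[C@@](O)(c1ccc(OCOC)c(CC=C(C)C)c1OC)C(=O)[O-].CC([NH3+])c1ccccc1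
F14 | step 5 | (2S)-2,3-dihydroxy-2-[2-methoxy-4-(methoxymethoxy)-3-(3-methylbut-2-en-1-yl)phenyl]propanoic acid | OC[C@@](O)(c1ccc(OCOC)c(CC=C(C)C)c1OC)C(=O)O
F15 | step 14 | (2,6-dihydroxy-4-methoxyphenyl){(4S)-4-[2-methoxy-4-(methoxymethoxy)-3-(3-methylbut-2-en-1-yl)phenyl]-2,2-dimethyl-1,3-dioxolan-4-yl}methanone | COc1cc(O)c(c(O)c1)C(=O)[C@@]2(COC(C)(C)O2)c3ccc(OCOC)c(CC=C(C)C)c3OC
F16 | step 14 | (2S)-1-(2,6-dihydroxy-4-methoxyphenyl)-2,3-dihydroxy-2-[2-methoxy-4-(methoxymethoxy)-3-(3-methylbut-2-en-1-yl)phenyl]propan-1-one | COc1cc(O)c(c(O)c1)C(=O)[C@@](O)(CO)c2ccc(OCOC)c(CC=C(C)C)c2OC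
A1 | alternative 1 | methyl (2S)-2-[(2-bromo-3,5-dimethoxyphenoxy)methyl]-3-diazo-2-(methoxymethoxy)-4-oxohex-5-enoate | COc1cc(OC)c(Br)c(c1)OC[C@@](OCOC)(C(=[N+]=[N-])C(=O)C=C)C(=O)OC
A2 | alternative 1 | 1-methoxy-5-methylhex-4-en-1-yne | COC#CCC=C(C)C
A3 | alternative 1 | methyl (2S)-3-(2-bromo-3,5-dimethoxyphenoxy)-2-[4-hydroxy-2-methoxy-3-(3-methylbut-2-en-1-yl)phenyl]-2-(methoxymethoxy)propanoate | COc1cc(OC)c(Br)c(c1)OC[C@@](OCOC)(c1ccc(O)c(CC=C(C)C)c1OC)C(=O)OC
A4 | alternative 2 | (2S)-1-(2,6-difluoro-4-methoxyphenyl)-3-hydroxy-2-(methoxymethoxy)-2-[2-methoxy-4-(methoxymethoxy)-3-(3-methylbut-2-en-1-yl)phenyl]propan-1-one | COc1cc(F)c(c(F)c1)C(=O)[C@@](OCOC)(CO)c1ccc(OCOC)c(CC=C(C)C)c1OC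
A5 | alternative 2 | (3S)-5-fluoro-7-methoxy-3-[2-methoxy-4-(methoxymethoxy)-3-(3-methylbut-2-en-1-yl)phenyl]-3-(methoxymethoxy)-2,3-dihydro-4H-chromen-4-one | COc1cc(F)c2c(c1)OC[C@@](OCOC)(c1ccc(OCOC)c(CC=C(C)C)c1OC)C2=O
A6 | alternative 3 | (5S)-2-tert-butyl-5-(hydroxymethyl)-5-[2-methoxy-4-(methoxymethoxy)-3-(3-methylbut-2-en-1-yl)phenyl]-1,3-dioxolan-4-one (acetal carbon not specified) | OC[C@@]1(c2ccc(OCOC)c(CC=C(C)C)c2OC)C(=O)OC(C(C)(C)C)O1
A7 | alternative 3 | 3,5-dimethoxybenzyne (1,2-didehydro-3,5-dimethoxybenzene) | COC1=CC(OC)=CC#C1
A8 | alternative 3 | (3S)-3-hydroxy-5,7-dimethoxy-3-[2-methoxy-4-(methoxymethoxy)-3-(3-methylbut-2-en-1-yl)phenyl]-2,3-dihydro-4H-chromen-4-one | COc1cc(OC)c2c(c1)OC[C@@](O)(c1ccc(OCOC)c(CC=C(C)C)c1OC)C2=O
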